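**Plan**

- Retrosynthesis: the C6 phenol is masked as a silyl ether and the C4 ketone as a benzylic methyl ether. The tertiary carbinol is cut at its two C–CH3 bonds back to a methyl ester, and the pyran ring is then cut at C3–C4 and O1–C2.
- Enabling feature: O1 is a phenol oxygen on C8a and C4 is the benzylic carbon on the adjacent C4a. C4–C4a–C8a–O1 of the pyranone ring is therefore an ortho-quinone methide derived from a salicylaldehyde, and C3–C2 is a 1,1-disubstituted alkene carrying the methyl group and the chain.
- Forward: the benzene ring is bought with bromine and both oxygens in place. The pyran ring, the only ring made, closes in a single three-component hetero-Diels–Alder step from salicylaldehyde, orthoformate and alkene. The chain is then completed by double methyl addition, C4 is oxidised to the ketone and the phenol is unmasked.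
- Stereochemistry: C2 (R) is the only stereocentre of the target. It is set in the cycloaddition by a confined chiral Brønsted acid; the C4 methoxy centre formed alongside is an epimer mixture that disappears on oxidation.

Key step: step 4

Assumption: the sense of induction for this alkene cannot be derived from precedent, so the enantiomer of the acid to be used is the one that screening shows to favour 2R. IDPi here means the imidodiphosphorimidate acid built from two like-handed 3,3′-bis[3,5-bis(trifluoromethyl)phenyl]-1,1′-binaphthalene-2,2′-diol units with an N-trifluoromethanesulfonyl group on each phosphorus.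

**Route**

Step 1
Reactants: 1 4-bromo-2,5-dimethoxybenzaldehyde
Product: 2 4-bromo-2,5-dihydroxybenzaldehyde
Conditions: BBr3 (3 equiv), CH2Cl2, −78 °C → rt; then H2O
Reagents that add atoms: none
Why: BBr3 demethylation of aryl methyl ethers should cleave both ethers, and the formyl group and the aryl bromide are tolerated.

Step 2
Reactants: 2 4-bromo-2,5-dihydroxybenzaldehyde
Product: 3 4-bromo-2-hydroxy-5-(triisopropylsilyloxy)benzaldehyde
Conditions: TIPSCl (1.05 equiv), imidazole (2.2 equiv), DMF, 0 °C → rt
Reagents that add atoms: triisopropylsilyl chloride, CC(C)[Si](Cl)(C(C)C)C(C)C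
Why: Site-selective phenol silylation (silyl chloride/imidazole) should fall on the 5-OH, because the 2-OH is held in a hydrogen bond to the formyl group and is the poorer nucleophile, while the ortho bromine makes the 5-OH the more acidic.

Step 3
Reactants: 4 methyl 5-oxohexanoate
Product: 5 methyl 5-methylhex-5-enoate
Conditions: Ph3PCH3Br (1.3 equiv), KOtBu (1.25 equiv), THF, 0 °C → rt
Reagents that add atoms: methyltriphenylphosphonium bromide, C[P+](c1ccccc1)(c1ccccc1)c1ccccc1.[Br-]
Why: Wittig methylenation with the unstabilised ylide should convert the ketone much faster than the methyl ester.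

Step 4
Reactants: 3 4-bromo-2-hydroxy-5-(triisopropylsilyloxy)benzaldehyde; 5 methyl 5-methylhex-5-enoate; 6 trimethyl orthoformate
Product: 9 methyl 4-[(2R)-7-bromo-4-methoxy-2-methyl-6-(triisopropylsilyloxy)-3,4-dihydro-2H-chromen-2-yl]butanoate (both C4 epimers), via dimethyl acetal 7 (not isolated), via 1-methoxy ortho-quinone methide 8 (not isolated)
Conditions: 5 (2 equiv), 6 (1.5 equiv), IDPi (5 mol %) of the handedness that delivers (2R)-9, 5 Å MS, CH2Cl2, −40 → −20 °C
Reagents that add atoms: none
Why: Proposed new method: the acid first converts 3 and 6 into dimethyl acetal 7 and then expels methanol to give the O-protonated form of 1-methoxy ortho-quinone methide 8, which stays hydrogen-bonded through its phenolic O–H inside the chiral anion; the terminal CH2 of alkene 5 attacks the benzylic carbon (C3–C4) and the tertiary cation developing at C2 is captured at once by the phenol oxygen (O1–C2). The closest known reactions are the achiral acid-catalysed three-component chroman synthesis from salicylaldehydes, orthoformates and alkenes and the chiral phosphoric acid-catalysed [4+2] cycloadditions of ortho-quinone methides with styrenes and enol ethers; what is new is enantiocontrol with a purely aliphatic 1,1-disubstituted alkene. The pyran ring closes in an asynchronous inverse-electron-demand oxa-[4+2] mode, which in the stepwise limit is a six-membered closure by oxygen capture of the C2 cation. The C2 stereocentre is set by the confined pocket of the catalyst, which has to present one face of the alkene by telling the methyl group from the ester-bearing chain, whereas C4 forms as both epimers and is removed later. The step needs Markovnikov regioselectivity, which the tertiary-cation character at C2 and the polarisation of the heterodiene secure, and it needs cycloaddition to outrun double-bond migration in 5, which the low temperature, the excess of 5 and the inertness of the ester, the aryl bromide and the aryl silyl ether support.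

Step 5
Reactants: 9 methyl 4-[(2R)-7-bromo-4-methoxy-2-methyl-6-(triisopropylsilyloxy)-3,4-dihydro-2H-chromen-2-yl]butanoate
Product: 11 5-[(2R)-7-bromo-4-methoxy-2-methyl-6-(triisopropylsilyloxy)-3,4-dihydro-2H-chromen-2-yl]-2-methylpentan-2-ol (both C4 epimers), via methyl ketone 10 (not isolated)
Conditions: MeMgBr (3.5 equiv), THF, 0 °C → rt; then aq. NH4Cl
Reagents that add atoms: methylmagnesium bromide, C[Mg]Br
Why: Double Grignard addition to the ester should run through the more electrophilic methyl ketone to the tertiary alcohol, while the aryl bromide, the aryl silyl ether, the benzylic methyl ether and the C2 centre are not touched by MeMgBr at this temperature.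

Step 6
Reactants: 11 5-[(2R)-7-bromo-4-methoxy-2-methyl-6-(triisopropylsilyloxy)-3,4-dihydro-2H-chromen-2-yl]-2-methylpentan-2-ol
Product: 13 (2R)-7-bromo-2-(4-hydroxy-4-methylpentyl)-2-methyl-6-(triisopropylsilyloxy)-2,3-dihydro-4H-chromen-4-one, via hemiketal 12 (not isolated)
Conditions: DDQ (1.5 equiv), CH2Cl2/pH 7 phosphate buffer (10:1), 0 °C → rt
Reagents that add atoms: water, O
Why: DDQ oxidative cleavage of an electron-rich benzylic ether (the manifold of para-methoxybenzyl ether removal) should abstract hydride from C4 with help from the methoxy group and the ortho ring oxygen, after which water adds and the hemiketal loses methanol, so both C4 epimers converge on the aryl ketone while the quaternary C2 centre and the silyl-protected ring stay intact.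

Step 7
Reactants: 13 (2R)-7-bromo-2-(4-hydroxy-4-methylpentyl)-2-methyl-6-(triisopropylsilyloxy)-2,3-dihydro-4H-chromen-4-one
Product: 14 (2R)-7-bromo-6-hydroxy-2-(4-hydroxy-4-methylpentyl)-2-methyl-2,3-dihydro-4H-chromen-4-one
Conditions: TBAF (1.2 equiv), AcOH (1.2 equiv), THF, 0 °C
Reagents that add atoms: none
Why: Fluoride desilylation of the aryl silyl ether should be fast, and the acetic acid buffer keeps fluoride and the released phenoxide from opening the β-aryloxy ketone by retro-oxa-Michael reaction, which would racemise C2.

**Compound list**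

1 | 4-bromo-2,5-dimethoxybenzaldehyde | O=Cc1cc(OC)c(Br)cc1OC | starting material
2 | 4-bromo-2,5-dihydroxybenzaldehyde | O=Cc1cc(O)c(Br)cc1O | intermediate
3 | 4-bromo-2-hydroxy-5-(triisopropylsilyloxy)benzaldehyde | O=Cc1cc(O[Si](C(C)C)(C(C)C)C(C)C)c(Br)cc1O | intermediate
4 | methyl 5-oxohexanoate | CC(=O)CCCC(=O)OC | starting material
5 | methyl 5-methylhex-5-enoate | C=C(C)CCCC(=O)OC | intermediate
6 | trimethyl orthoformate | COC(OC)OC | starting material
7 | 5-bromo-2-(dimethoxymethyl)-4-(triisopropylsilyloxy)phenol (dimethyl acetal, not isolated) | COC(OC)c1cc(O[Si](C(C)C)(C(C)C)C(C)C)c(Br)cc1O | intermediate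
8 | 3-bromo-6-(methoxymethylidene)-4-(triisopropylsilyloxy)cyclohexa-2,4-dien-1-one (1-methoxy ortho-quinone methide, reacts as its O-protonated ion pair, not isolated) | COC=C1C=C(O[Si](C(C)C)(C(C)C)C(C)C)C(Br)=CC1=O | intermediate
9 | methyl 4-[(2R)-7-bromo-4-methoxy-2-methyl-6-(triisopropylsilyloxy)-3,4-dihydro-2H-chromen-2-yl]butanoate (both C4 epimers) | COC(=O)CCC[C@]1(C)CC(OC)c2cc(O[Si](C(C)C)(C(C)C)C(C)C)c(Br)cc2O1 | intermediate
10 | 5-[(2R)-7-bromo-4-methoxy-2-methyl-6-(triisopropylsilyloxy)-3,4-dihydro-2H-chromen-2-yl]pentan-2-one (methyl ketone, not isolated) | CC(=O)CCC[C@]1(C)CC(OC)c2cc(O[Si](C(C)C)(C(C)C)C(C)C)c(Br)cc2O1 | intermediate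
11 | 5-[(2R)-7-bromo-4-methoxy-2-methyl-6-(triisopropylsilyloxy)-3,4-dihydro-2H-chromen-2-yl]-2-methylpentan-2-ol (both C4 epimers) | CC(C)(O)CCC[C@]1(C)CC(OC)c2cc(O[Si](C(C)C)(C(C)C)C(C)C)c(Br)cc2O1 | intermediate
12 | (2R)-7-bromo-2-(4-hydroxy-4-methylpentyl)-4-methoxy-2-methyl-6-(triisopropylsilyloxy)-3,4-dihydro-2H-chromen-4-ol (hemiketal, not isolated) | CC(C)(O)CCC[C@]1(C)CC(O)(OC)c2cc(O[Si](C(C)C)(C(C)C)C(C)C)c(Br)cc2O1 | intermediate
13 | (2R)-7-bromo-2-(4-hydroxy-4-methylpentyl)-2-methyl-6-(triisopropylsilyloxy)-2,3-dihydro-4H-chromen-4-one | CC(C)(O)CCC[C@]1(C)CC(=O)c2cc(O[Si](C(C)C)(C(C)C)C(C)C)c(Br)cc2O1 | intermediate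
14 | (2R)-7-bromo-6-hydroxy-2-(4-hydroxy-4-methylpentyl)-2-methyl-2,3-dihydro-4H-chromen-4-one | CC(C)(O)CCC[C@]1(C)CC(=O)c2cc(O)c(Br)cc2O1 | target

**Step count**

Total steps: 7. Longest linear sequence: 6 steps (1 → 2 → 3 → 9 → 11 → 13 → 14; step 3 supplies the alkene in a one-step side branch).

**Steps most likely to fail**

Step 4 (Proposed new method). The chiral anion may not discriminate the two faces of the alkene well enough, because methyl and the methylene chain differ little at the reacting carbon; acid-induced migration of the double bond of 5 may also compete with cycloaddition. The fallback sets out from 3, 5 and 6 and gives up catalyst control in favour of resolution. The three components are combined under a catalytic achiral acid (trifluoromethanesulfonic acid, CH2Cl2, 0 °C), which is the known racemic reaction, and should give, by way of 7 and 8, racemic methyl 4-[7-bromo-4-methoxy-2-methyl-6-(triisopropylsilyloxy)-3,4-dihydro-2H-chromen-2-yl]butanoate F1. Excess MeMgBr in THF should then take F1 through racemic 5-[7-bromo-4-methoxy-2-methyl-6-(triisopropylsilyloxy)-3,4-dihydro-2H-chromen-2-yl]pentan-2-one F2 to racemic 5-[7-bromo-4-methoxy-2-methyl-6-(triisopropylsilyloxy)-3,4-dihydro-2H-chromen-2-yl]-2-methylpentan-2-ol F3. DDQ in buffered wet CH2Cl2 should oxidise F3 through racemic 7-bromo-2-(4-hydroxy-4-methylpentyl)-4-methoxy-2-methyl-6-(triisopropylsilyloxy)-3,4-dihydro-2H-chromen-4-ol F4 to racemic 7-bromo-2-(4-hydroxy-4-methylpentyl)-2-methyl-6-(triisopropylsilyloxy)-2,3-dihydro-4H-chromen-4-one F5, in which C2 is the only stereocentre. Preparative supercritical-fluid chromatography on a chiral stationary phase should separate F5 into the unwanted (2S)-7-bromo-2-(4-hydroxy-4-methylpentyl)-2-methyl-6-(triisopropylsilyloxy)-2,3-dihydro-4H-chromen-4-one F6 and the (2R) enantiomer, which is compound 13, where the route is rejoined.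

Step 6. Hydride abstraction at C4 may be outpaced by oxidative degradation of the silylated hydroquinone ring, or may stall because the bromine lowers the electron density of the arene. The fallback sets out from 11 and replaces the oxidative cleavage by solvolysis followed by alcohol oxidation. Dilute HCl in THF/water at room temperature should exchange the activated benzylic methoxy group for hydroxyl and give (2R)-7-bromo-2-(4-hydroxy-4-methylpentyl)-2-methyl-6-(triisopropylsilyloxy)-3,4-dihydro-2H-chromen-4-ol F7 as both C4 epimers. Dess–Martin periodinane (NaHCO3, CH2Cl2, rt) should then oxidise the secondary benzylic alcohol, leaving the tertiary one, and return the route to compound 13.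

Step 2. Silylation may lose its site selectivity, with the chelated 2-OH or both phenols being silylated, since the ortho bromine hinders the 5-OH towards the bulky silyl chloride. The fallback sets out from 2 and silylates exhaustively with TIPSOTf and 2,6-lutidine in CH2Cl2 to give 4-bromo-2,5-bis(triisopropylsilyloxy)benzaldehyde F8. The silyl ether next to the formyl group is the more labile one, because its phenoxide is stabilised by the ortho carbonyl, and should be removed selectively with K2CO3 in MeOH at 0 °C, which comes back to compound 3.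

**Further compounds**

F1 | step 4 | racemic methyl 4-[7-bromo-4-methoxy-2-methyl-6-(triisopropylsilyloxy)-3,4-dihydro-2H-chromen-2-yl]butanoate | COC(=O)CCCC1(C)CC(OC)c2cc(O[Si](C(C)C)(C(C)C)C(C)C)c(Br)cc2O1
F2 | step 4 | racemic 5-[7-bromo-4-methoxy-2-methyl-6-(triisopropylsilyloxy)-3,4-dihydro-2H-chromen-2-yl]pentan-2-one | CC(=O)CCCC1(C)CC(OC)c2cc(O[Si](C(C)C)(C(C)C)C(C)C)c(Br)cc2O1
F3 | step 4 | racemic 5-[7-bromo-4-methoxy-2-methyl-6-(triisopropylsilyloxy)-3,4-dihydro-2H-chromen-2-yl]-2-methylpentan-2-ol | CC(C)(O)CCCC1(C)CC(OC)c2cc(O[Si](C(C)C)(C(C)C)C(C)C)c(Br)cc2O1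
F4 | step 4 | racemic 7-bromo-2-(4-hydroxy-4-methylpentyl)-4-methoxy-2-methyl-6-(triisopropylsilyloxy)-3,4-dihydro-2H-chromen-4-ol | CC(C)(O)CCCC1(C)CC(O)(OC)c2cc(O[Si](C(C)C)(C(C)C)C(C)C)c(Br)cc2O1
F5 | step 4 | racemic 7-bromo-2-(4-hydroxy-4-methylpentyl)-2-methyl-6-(triisopropylsilyloxy)-2,3-dihydro-4H-chromen-4-one | CC(C)(O)CCCC1(C)CC(=O)c2cc(O[Si](C(C)C)(C(C)C)C(C)C)c(Br)cc2O1
F6 | step 4 | (2S)-7-bromo-2-(4-hydroxy-4-methylpentyl)-2-methyl-6-(triisopropylsilyloxy)-2,3-dihydro-4H-chromen-4-one | CC(C)(O)CCC[C@@]1(C)CC(=O)c2cc(O[Si](C(C)C)(C(C)C)C(C)C)c(Br)cc2O1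
F7 | step 6 | (2R)-7-bromo-2-(4-hydroxy-4-methylpentyl)-2-methyl-6-(triisopropylsilyloxy)-3,4-dihydro-2H-chromen-4-ol (both C4 epimers) | CC(C)(O)CCC[C@]1(C)CC(O)c2cc(O[Si](C(C)C)(C(C)C)C(C)C)c(Br)cc2O1
F8 | step 2 | 4-bromo-2,5-bis(triisopropylsilyloxy)benzaldehyde | O=Cc1cc(O[Si](C(C)C)(C(C)C)C(C)C)c(Br)cc1O[Si](C(C)C)(C(C)C)C(C)C
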